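**Retrosynthetic overview** (isochromene numbering: O2, C1, C3, C4, C4a, C5–C8, C8a)
1. Ring A (pyran) is closed last: O2–C3 by gold-catalysed 6-endo hydroalkoxylation of a 2-(hydroxymethyl)-3-enynyl-cyclohexenone. C1 comes from formaldehyde, and C3/C4/propenyl from (E)-pent-3-en-1-yne added to the ring B enone.
2. Both stereocentres come from one CBS desymmetrising reduction of a mirror-symmetric 2-aroyloxy-2-methylcyclohexane-1,3-dione (hydride anti to the ester gives the cis hydroxy ester).
3. Key disconnection: the hindered tertiary ester C7–O bond, made at the carboxylate oxygen by manganese-mediated radical acyloxylation of 2-methylcyclohexane-1,3-dione with the complete aryl acid.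
4. The aryl acid comes from methyl acetoacetate (dianion self-condensation to methyl orsellinate, MOM/methyl ethers, saponification).
5. Ring order: arene, then ring B (bought as the dione, then functionalised), then ring A.

Assumption: (E)-pent-3-en-1-yne (13) is bought as the trans isomer (or as an E-rich mixture that is fractionated).

**Step 1**
Reactants: 1 methyl acetoacetate (2 equiv)
Product: 3 methyl 2,4-dihydroxy-6-methylbenzoate (methyl orsellinate), via methyl 3,5,7-trioxooctanoate 2 (not isolated)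
Conditions: NaH (1.0 equiv), THF, 0 °C; n-BuLi (1.05 equiv), −78 °C → rt, then reflux; 2 M HCl
Reagents that add atoms: none
Why: Harris-type dianion chemistry, in which the γ-carbanion of the acetoacetate dianion acylates a second ester (Claisen) to give triketo ester 2, which closes by intramolecular aldol condensation and aromatises to the resorcylate.

**Step 2**
Reactants: 3 methyl 2,4-dihydroxy-6-methylbenzoate
Product: 5 methyl 2-methoxy-4-(methoxymethoxy)-6-methylbenzoate, via methyl 2-hydroxy-4-(methoxymethoxy)-6-methylbenzoate 4 (not isolated)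
Conditions: MOMCl (1.1 equiv), K2CO3 (4 equiv), acetone, 0 °C → rt; then MeI (3 equiv), reflux
Reagents that add atoms: chloromethyl methyl ether (MOMCl), COCCl; iodomethane, CI
Why: Two Williamson etherifications in sequence, the free 4-OH reacting first with MOMCl while the 2-OH, hydrogen-bonded to the ester, is methylated only with MeI at reflux.

**Step 3**
Reactants: 5 methyl 2-methoxy-4-(methoxymethoxy)-6-methylbenzoate
Product: 6 2-methoxy-4-(methoxymethoxy)-6-methylbenzoic acid
Conditions: KOH (6 equiv), DMSO/H2O 4:1, 80 °C; then 1 M HCl to pH 4, 0 °C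
Reagents that add atoms: potassium hydroxide, [K+].[OH-]
Why: Saponification of the doubly ortho-substituted ester forced by hot aqueous DMSO; the MOM acetal is base-stable and survives the brief cold acidification.

**Step 4**
Reactants: 7 cyclohexane-1,3-dione
Product: 8 2-methylcyclohexane-1,3-dione
Conditions: MeI (1.3 equiv), NaOH (1.0 equiv), H2O/1,4-dioxane, reflux
Reagents that add atoms: iodomethane, CI
Why: C-alkylation of the 1,3-dione enolate, with the soft iodide in aqueous medium favouring C- over O-methylation.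

**Step 5** (key step)
Reactants: 8 2-methylcyclohexane-1,3-dione; 6 2-methoxy-4-(methoxymethoxy)-6-methylbenzoic acid
Product: 9 1-methyl-2,6-dioxocyclohexyl 2-methoxy-4-(methoxymethoxy)-6-methylbenzoate
Conditions: Mn(OAc)3·2H2O (2.4 equiv), 6 (3.0 equiv), benzene, reflux with Dean–Stark trap (AcOH/H2O removed), Ar; excess 6 recovered with aq. NaHCO3
Reagents that add atoms: none
Why: Proposed new method: trivalent manganese oxidises the enol of 8 by one electron to the tertiary 1,3-dicarbonyl radical, which is quenched by carboxylate ligand transfer from a second trivalent manganese aroate (formed by acetate/aroate exchange as AcOH distils off), so the hindered ester C–O bond forms at the carboxylate oxygen and not at the shielded acyl carbon; the closest known reaction type is Mn(OAc)3 α-acetoxylation of 1,3-dicarbonyls and α′-acyloxylation of enones with added carboxylic acids, and no stereocentre arises because 9 has a mirror plane (the new quaternary carbon is prochiral).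

**Step 6**
Reactants: 9 1-methyl-2,6-dioxocyclohexyl 2-methoxy-4-(methoxymethoxy)-6-methylbenzoate
Product: 10 (1R,2R)-2-hydroxy-1-methyl-6-oxocyclohexyl 2-methoxy-4-(methoxymethoxy)-6-methylbenzoate
Conditions: (S)-2-methyl-CBS-oxazaborolidine (20 mol%), BH3·SMe2 (0.7 equiv), THF, −30 °C; MeOH quench
Reagents that add atoms: none
Why: Corey–Bakshi–Shibata reduction used as a desymmetrisation, in which the (S)-catalyst gives the (R)-carbinol (quaternary carbon as the large group) and the carbonyl that reacts is the one able to take hydride anti to the pseudo-axial aroyloxy group (Felkin–Anh polar control), so the OH ends cis to the ester and the same event fixes the quaternary centre as R.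

**Step 7**
Reactants: 10 (1R,2R)-2-hydroxy-1-methyl-6-oxocyclohexyl 2-methoxy-4-(methoxymethoxy)-6-methylbenzoate
Product: 12 (1R,6R)-6-[(tert-butyldimethylsilyl)oxy]-1-methyl-2-oxocyclohex-3-en-1-yl 2-methoxy-4-(methoxymethoxy)-6-methylbenzoate, via bis-silylated enol ether 11 (not isolated)
Conditions: TBSOTf (2.5 equiv), Et3N (4 equiv), CH2Cl2, 0 °C → rt; solvent exchange; Pd(OAc)2 (1.1 equiv), MeCN, 40 °C
Reagents that add atoms: tert-butyldimethylsilyl trifluoromethanesulfonate (TBSOTf), CC(C)(C)[Si](C)(C)OS(=O)(=O)C(F)(F)F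
Why: The silyl triflate/amine pair silylates the alcohol and turns the only enolisable side of the ketone into its silyl enol ether, and Saegusa–Ito oxidation (divalent palladium enolate, β-hydride elimination) gives the enone without touching either stereocentre.

**Step 8**
Reactants: 12 (1R,6R)-6-[(tert-butyldimethylsilyl)oxy]-1-methyl-2-oxocyclohex-3-en-1-yl 2-methoxy-4-(methoxymethoxy)-6-methylbenzoate; 13 (E)-pent-3-en-1-yne
Product: 16 (1R,6R)-6-[(tert-butyldimethylsilyl)oxy]-1-methyl-2-oxo-4-[(E)-pent-3-en-1-yn-1-yl]cyclohex-3-en-1-yl 2-methoxy-4-(methoxymethoxy)-6-methylbenzoate, via alkynylzinc bromide 14 (not isolated), via β-alkynyl silyl enol ether 15 (not isolated)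
Conditions: 13 (1.5 equiv), n-BuLi, THF, −78 °C; ZnBr2, 0 °C; then 12, TBSOTf (1.5 equiv), −40 °C; solvent exchange; Pd(OAc)2 (1.1 equiv), MeCN, rt
Reagents that add atoms: none
Why: Silyl-triflate-promoted conjugate addition of the alkynylzinc halide to the s-trans enone gives the β-alkynyl silyl enol ether (its new C4a stereocentre is transient), and a second Saegusa–Ito oxidation restores the enone with the enyne on the β-carbon.

**Step 9**
Reactants: 16 (1R,6R)-6-[(tert-butyldimethylsilyl)oxy]-1-methyl-2-oxo-4-[(E)-pent-3-en-1-yn-1-yl]cyclohex-3-en-1-yl 2-methoxy-4-(methoxymethoxy)-6-methylbenzoate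
Product: 18 (1R,6R)-6-[(tert-butyldimethylsilyl)oxy]-3-(hydroxymethyl)-1-methyl-2-oxo-4-[(E)-pent-3-en-1-yn-1-yl]cyclohex-3-en-1-yl 2-methoxy-4-(methoxymethoxy)-6-methylbenzoate, via deconjugated aldol adduct 17 (not isolated)
Conditions: LiN(iPr)2 (1.1 equiv), THF, −78 °C; CH2O (gas from cracked paraformaldehyde), −78 °C; AcOH; then DBU (0.2 equiv), CH2Cl2, 0 °C
Reagents that add atoms: formaldehyde, C=O
Why: With no α′-hydrogen the amide base can only form the extended dienolate (γ-deprotonation at C5), which undergoes aldol addition to formaldehyde at the α-carbon (kinetic α-selectivity of dienolates), and DBU returns the double bond to conjugation so the transient C8a stereocentre is lost.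

**Step 10**
Reactants: 18 (1R,6R)-6-[(tert-butyldimethylsilyl)oxy]-3-(hydroxymethyl)-1-methyl-2-oxo-4-[(E)-pent-3-en-1-yn-1-yl]cyclohex-3-en-1-yl 2-methoxy-4-(methoxymethoxy)-6-methylbenzoate
Product: 20 (6R,7R)-6-hydroxy-7-methyl-8-oxo-3-[(E)-prop-1-en-1-yl]-5,6,7,8-tetrahydro-1H-isochromen-7-yl 4-hydroxy-2-methoxy-6-methylbenzoate (target), via protected isochromenone 19 (not isolated)
Conditions: Ph3PAuNTf2 (2 mol%), CH2Cl2, rt; then MeOH, HCl (1.25 M in MeOH), 0 °C → rt
Reagents that add atoms: none
Why: Monovalent gold activates the alkyne for 6-endo-dig hydroalkoxylation (cycloisomerisation) by the primary alcohol at the alkyne carbon whose positive charge the propenyl group stabilises, giving the conjugated 1H-isochromenone, and acid methanolysis then removes the silyl ether and the MOM acetal while the hindered tertiary aryl ester neither migrates nor cleaves.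

**Compound list**
1 | methyl acetoacetate | COC(=O)CC(C)=O | starting material
2 | methyl 3,5,7-trioxooctanoate | COC(=O)CC(=O)CC(=O)CC(C)=O | intermediate
3 | methyl 2,4-dihydroxy-6-methylbenzoate (methyl orsellinate) | COC(=O)c1c(C)cc(O)cc1O | intermediate
4 | methyl 2-hydroxy-4-(methoxymethoxy)-6-methylbenzoate | COC(=O)c1c(C)cc(OCOC)cc1O | intermediate
5 | methyl 2-methoxy-4-(methoxymethoxy)-6-methylbenzoate | COC(=O)c1c(C)cc(OCOC)cc1OC | intermediate
6 | 2-methoxy-4-(methoxymethoxy)-6-methylbenzoic acid | OC(=O)c1c(C)cc(OCOC)cc1OC | intermediate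
7 | cyclohexane-1,3-dione | O=C1CCCC(=O)C1 | starting material
8 | 2-methylcyclohexane-1,3-dione | CC1C(=O)CCCC1=O | intermediate
9 | 1-methyl-2,6-dioxocyclohexyl 2-methoxy-4-(methoxymethoxy)-6-methylbenzoate | CC1(OC(=O)c2c(C)cc(OCOC)cc2OC)C(=O)CCCC1=O | intermediate
10 | (1R,2R)-2-hydroxy-1-methyl-6-oxocyclohexyl 2-methoxy-4-(methoxymethoxy)-6-methylbenzoate | O=C1[C@](C)(OC(=O)c2c(C)cc(OCOC)cc2OC)[C@H](O)CCC1 | intermediate
11 | (1R,6R)-2,6-bis[(tert-butyldimethylsilyl)oxy]-1-methylcyclohex-2-en-1-yl 2-methoxy-4-(methoxymethoxy)-6-methylbenzoate | C1(O[Si](C)(C)C(C)(C)C)[C@](C)(OC(=O)c2c(C)cc(OCOC)cc2OC)[C@H](O[Si](C)(C)C(C)(C)C)CCC=1 | intermediate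
12 | (1R,6R)-6-[(tert-butyldimethylsilyl)oxy]-1-methyl-2-oxocyclohex-3-en-1-yl 2-methoxy-4-(methoxymethoxy)-6-methylbenzoate | O=C1[C@](C)(OC(=O)c2c(C)cc(OCOC)cc2OC)[C@H](O[Si](C)(C)C(C)(C)C)CC=C1 | intermediate
13 | (E)-pent-3-en-1-yne | C/C=C/C#C | starting material
14 | bromo[(E)-pent-3-en-1-yn-1-yl]zinc | C/C=C/C#C[Zn]Br | intermediate
15 | (1R,6R)-2,6-bis[(tert-butyldimethylsilyl)oxy]-1-methyl-4-[(E)-pent-3-en-1-yn-1-yl]cyclohex-2-en-1-yl 2-methoxy-4-(methoxymethoxy)-6-methylbenzoate (C4 epimers) | C1(O[Si](C)(C)C(C)(C)C)[C@](C)(OC(=O)c2c(C)cc(OCOC)cc2OC)[C@H](O[Si](C)(C)C(C)(C)C)CC(C#C/C=C/C)C=1 | intermediate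
16 | (1R,6R)-6-[(tert-butyldimethylsilyl)oxy]-1-methyl-2-oxo-4-[(E)-pent-3-en-1-yn-1-yl]cyclohex-3-en-1-yl 2-methoxy-4-(methoxymethoxy)-6-methylbenzoate | O=C1[C@](C)(OC(=O)c2c(C)cc(OCOC)cc2OC)[C@H](O[Si](C)(C)C(C)(C)C)CC(C#C/C=C/C)=C1 | intermediate
17 | (1R,6R)-6-[(tert-butyldimethylsilyl)oxy]-3-(hydroxymethyl)-1-methyl-2-oxo-4-[(E)-pent-3-en-1-yn-1-yl]cyclohex-4-en-1-yl 2-methoxy-4-(methoxymethoxy)-6-methylbenzoate (C3 epimers) | O=C1[C@](C)(OC(=O)c2c(C)cc(OCOC)cc2OC)[C@H](O[Si](C)(C)C(C)(C)C)C=C(C#C/C=C/C)C1CO | intermediate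
18 | (1R,6R)-6-[(tert-butyldimethylsilyl)oxy]-3-(hydroxymethyl)-1-methyl-2-oxo-4-[(E)-pent-3-en-1-yn-1-yl]cyclohex-3-en-1-yl 2-methoxy-4-(methoxymethoxy)-6-methylbenzoate | O=C1[C@](C)(OC(=O)c2c(C)cc(OCOC)cc2OC)[C@H](O[Si](C)(C)C(C)(C)C)CC(C#C/C=C/C)=C1CO | intermediate
19 | (6R,7R)-6-[(tert-butyldimethylsilyl)oxy]-7-methyl-8-oxo-3-[(E)-prop-1-en-1-yl]-5,6,7,8-tetrahydro-1H-isochromen-7-yl 2-methoxy-4-(methoxymethoxy)-6-methylbenzoate | C/C=C/C1=CC2=C(CO1)C(=O)[C@](C)(OC(=O)c1c(C)cc(OCOC)cc1OC)[C@H](O[Si](C)(C)C(C)(C)C)C2 | intermediate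
20 | (6R,7R)-6-hydroxy-7-methyl-8-oxo-3-[(E)-prop-1-en-1-yl]-5,6,7,8-tetrahydro-1H-isochromen-7-yl 4-hydroxy-2-methoxy-6-methylbenzoate | C/C=C/C1=CC2=C(CO1)C(=O)[C@](C)(OC(=O)c1c(C)cc(O)cc1OC)[C@H](O)C2 | target

**Totals**
Total step count: 10.
Longest linear sequence: 9 steps (steps 1, 2, 3, 5, 6, 7, 8, 9, 10; step 4 and compound 13 are side branches).

**Three steps most likely to fail, with fallbacks**

Step 5. The ligand transfer may lose to acetoxylation, to oxidation of the electron-rich arene of 6, or to enol dimerisation. The fallback replaces the one-electron oxygen transfer by a two-electron one on trivalent iodine. It sets out from 6 and 8: 6 (2.2 equiv) and PhI(OAc)2 are heated in chlorobenzene under vacuum to strip AcOH, giving bis[2-methoxy-4-(methoxymethoxy)-6-methylbenzoyloxy](phenyl)-λ3-iodane F1. F1 then transfers one aroyloxy group to the potassium enolate of 8 (K2CO3, MeCN, rt) by ligand coupling, and the route is rejoined at 9.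

Step 9. The extended enolate has carbanion character at C5, next to the silyloxy-bearing carbon, so it may expel silanolate, and the aldol may also be poorly regioselective. The fallback avoids enolate chemistry and makes the C8a–C1 bond by cross-coupling. It sets out from 16: I2/pyridine in CH2Cl2 gives (1R,6R)-6-[(tert-butyldimethylsilyl)oxy]-3-iodo-1-methyl-2-oxo-4-[(E)-pent-3-en-1-yn-1-yl]cyclohex-3-en-1-yl 2-methoxy-4-(methoxymethoxy)-6-methylbenzoate F2. Stille coupling of F2 with (tributylstannyl)methanol (Pd(PPh3)4, zerovalent palladium, 1,4-dioxane, 80 °C) returns to the route at 18.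

Step 10. The push–pull dienyl ether of 19 and 20 may not tolerate methanolic HCl (solvolysis or methanol addition at C3). The fallback changes the order of events so that the acid-labile ring is formed last. It sets out from 18: HCl/MeOH first removes both protecting groups while no enol ether is present, giving (1R,6R)-6-hydroxy-3-(hydroxymethyl)-1-methyl-2-oxo-4-[(E)-pent-3-en-1-yn-1-yl]cyclohex-3-en-1-yl 4-hydroxy-2-methoxy-6-methylbenzoate F3. Ring A is then closed as the final operation under neutral conditions (Ph3PAuNTf2, CH2Cl2/THF, rt), arriving directly at 20.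

**Further compounds**
F1 | step 5 | bis[2-methoxy-4-(methoxymethoxy)-6-methylbenzoyloxy](phenyl)-λ3-iodane | O=C(OI(OC(=O)c1c(C)cc(OCOC)cc1OC)c1ccccc1)c1c(C)cc(OCOC)cc1OC
F2 | step 9 | (1R,6R)-6-[(tert-butyldimethylsilyl)oxy]-3-iodo-1-methyl-2-oxo-4-[(E)-pent-3-en-1-yn-1-yl]cyclohex-3-en-1-yl 2-methoxy-4-(methoxymethoxy)-6-methylbenzoate | O=C1[C@](C)(OC(=O)c2c(C)cc(OCOC)cc2OC)[C@H](O[Si](C)(C)C(C)(C)C)CC(C#C/C=C/C)=C1I
F3 | step 10 | (1R,6R)-6-hydroxy-3-(hydroxymethyl)-1-methyl-2-oxo-4-[(E)-pent-3-en-1-yn-1-yl]cyclohex-3-en-1-yl 4-hydroxy-2-methoxy-6-methylbenzoate | O=C1[C@](C)(OC(=O)c2c(C)cc(O)cc2OC)[C@H](O)CC(C#C/C=C/C)=C1CO
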